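**Plan**

- Retrosynthesis: the C3 ester, the C8=C17 methylidene and the C13–C16/C14–C15 bonds of the side chain (from an alkyne) are cut first. Ring A (C3–C4) and ring B (C5–C10) are then opened together to an acyclic dialdehyde, which is cut at C10–C1, C10=C20 and C8–C9.
- Forward: a syn-aldol joins C8–C9; Weinreb amide, Grignard addition and methylenation give the C10=C20H2 alkene with the C1–C3 arm. One operation then closes ring B (C5–C10) and, last, ring A (C3–C4). Methylalumination/hydroxymethylation, angeloylation and C8 methylenation finish the route.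
- Enabling feature: in ring A the C3 oxygen and the C19 oxygen on quaternary C4 are 1,3-related (aldol retron across C3–C4), C5 is β to C19, and the neighbouring quaternary C10 carries a methyl group. C10 is therefore the tertiary radical of a C10=C20 methylidene, and an enal at C5=C4–C19 accepts it.
- Stereochemistry: C9 (and a temporary C8 silyloxy centre) come from an auxiliary-controlled syn-aldol; C10, C5, C4 and C3 are relayed from C9 in the cascade; 13E comes from syn-carboalumination; the angelate Z geometry comes from angelic acid.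

Key step: step 14

Remark: labdane numbering (C1–C20) is used for positions; the target is read as the ent-labdane (3R,4S,5S,9R,10S; 13E; ester 2Z), i.e. trans-decalin, 3-O-acyl equatorial and cis to the C10 methyl, C4 hydroxymethyl equatorial.

Step 1
Reactants: 1 ethyl pent-4-enoate; 2 methacrolein
Product: 3 ethyl (4E)-5-methyl-6-oxohex-4-enoate
Conditions: Grubbs II (3 mol%), excess 2, CH2Cl2, 40 °C
Reagents that add atoms: none
Why: Olefin cross-metathesis of a terminal alkene with methacrolein should give the trisubstituted 2-methyl enal as the thermodynamically preferred E isomer.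

Step 2
Reactants: 3 ethyl (4E)-5-methyl-6-oxohex-4-enoate
Product: 4 ethyl (4E)-6-hydroxy-5-methylhex-4-enoate
Conditions: NaBH4, CeCl3·7H2O, MeOH, 0 °C
Reagents that add atoms: none
Why: Luche reduction should reduce the enal 1,2 and leave the ester and the alkene geometry untouched.

Step 3
Reactants: 4 ethyl (4E)-6-hydroxy-5-methylhex-4-enoate
Product: 5 ethyl (4E)-6-[(tert-butyldimethylsilyl)oxy]-5-methylhex-4-enoate
Conditions: TBSCl, imidazole, CH2Cl2, rt
Reagents that add atoms: tert-butyldimethylsilyl chloride, CC(C)(C)[Si](C)(C)Cl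
Why: Standard silylation of a primary allylic alcohol.

Step 4
Reactants: 5 ethyl (4E)-6-[(tert-butyldimethylsilyl)oxy]-5-methylhex-4-enoate
Product: 6 (4E)-6-[(tert-butyldimethylsilyl)oxy]-5-methylhex-4-enal
Conditions: DIBAL-H (1.05 equiv), CH2Cl2, −78 °C; Rochelle salt
Reagents that add atoms: none
Why: Partial reduction of the ethyl ester should stop at the aldehyde because the aluminium hemiacetal is stable at −78 °C.

Step 5
Reactants: 7 hex-5-ynoic acid
Product: 9 6-(trimethylsilyl)hex-5-ynoic acid, via trimethylsilyl 6-(trimethylsilyl)hex-5-ynoate 8 (not isolated)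
Conditions: n-BuLi (2.1 equiv), THF, −78 °C; TMSCl (2.2 equiv), −78 °C → rt; 1 M HCl
Reagents that add atoms: trimethylsilyl chloride, C[Si](C)(C)Cl
Why: The carboxylate/acetylide dianion is silylated on carbon and oxygen, and aqueous acid cleaves only the silyl ester.

Step 6
Reactants: 9 6-(trimethylsilyl)hex-5-ynoic acid; 10 (4R)-4-benzyl-1,3-oxazolidin-2-one
Product: 12 (4R)-4-benzyl-3-[6-(trimethylsilyl)hex-5-ynoyl]-1,3-oxazolidin-2-one, via 6-(trimethylsilyl)hex-5-ynoic pivalic anhydride 11 (not isolated)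
Conditions: PivCl, Et3N, THF, −20 °C; then 10, LiCl, −20 °C → rt
Reagents that add atoms: none
Why: N-acylation of the oxazolidinone through the pivaloyl mixed anhydride is a standard way to load the Evans auxiliary.

Step 7
Reactants: 12 (4R)-4-benzyl-3-[6-(trimethylsilyl)hex-5-ynoyl]-1,3-oxazolidin-2-one; 6 (4E)-6-[(tert-butyldimethylsilyl)oxy]-5-methylhex-4-enal
Product: 14 (4R)-4-benzyl-3-[(2R,3S,6E)-8-[(tert-butyldimethylsilyl)oxy]-3-hydroxy-7-methyl-2-[4-(trimethylsilyl)but-3-yn-1-yl]oct-6-enoyl]-1,3-oxazolidin-2-one, via dibutylboron Z-enolate 13 (not isolated)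
Conditions: n-Bu2BOTf, i-Pr2NEt, CH2Cl2, 0 °C; 6, −78 → 0 °C; pH 7 buffer, MeOH, H2O2
Reagents that add atoms: none
Why: Evans syn-aldol: the Z-boron enolate reacts through a Zimmerman–Traxler chair on the face away from the benzyl group, which sets C9 (acyl C2, R) and the temporary C8 carbinol (acyl C3, S).

Step 8
Reactants: 14 the syn-aldol adduct
Product: 15 (2R,3S,6E)-8-[(tert-butyldimethylsilyl)oxy]-3-hydroxy-N-methoxy-N,7-dimethyl-2-[4-(trimethylsilyl)but-3-yn-1-yl]oct-6-enamide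
Conditions: MeNHOMe·HCl, AlMe3, CH2Cl2, −20 → 0 °C
Reagents that add atoms: N,O-dimethylhydroxylamine hydrochloride, CNOC.Cl
Why: Aluminium amide transamination of a β-hydroxy imide (Weinreb amide formation) is assisted by the free hydroxyl and releases the auxiliary without touching C9.

Step 9
Reactants: 15 the β-hydroxy Weinreb amide
Product: 16 (2R,3S,6E)-3,8-bis[(tert-butyldimethylsilyl)oxy]-N-methoxy-N,7-dimethyl-2-[4-(trimethylsilyl)but-3-yn-1-yl]oct-6-enamide
Conditions: TBSOTf, 2,6-lutidine, CH2Cl2, −78 → 0 °C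
Reagents that add atoms: tert-butyldimethylsilyl triflate, CC(C)(C)[Si](C)(C)OS(=O)(=O)C(F)(F)F
Why: Silylation of the secondary alcohol; a silyl group is chosen for C8–O so that no weak C–H bond lies 1,5 to the later C10 radical.

Step 10
Reactants: 16 the bis-silyl Weinreb amide; 17 (3-bromopropoxy)(tert-butyl)dimethylsilane
Product: 19 (5R,6S,9E)-1,6,11-tris[(tert-butyldimethylsilyl)oxy]-10-methyl-5-[4-(trimethylsilyl)but-3-yn-1-yl]undec-9-en-4-one, via Grignard reagent 18 (not isolated)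
Conditions: 17, Mg, THF; then 16, 0 °C; aq. NH4Cl
Reagents that add atoms: none
Why: Grignard addition to a Weinreb amide should stop at the ketone through the chelated tetrahedral intermediate, so C9 is not exposed to base as a ketone α-centre.

Step 11
Reactants: 19 the C10 ketone
Product: 20 (2E,6S,7S)-1,6,11-tris[(tert-butyldimethylsilyl)oxy]-2-methyl-8-methylidene-7-[4-(trimethylsilyl)but-3-yn-1-yl]undec-2-ene
Conditions: Zn, CH2Br2, TiCl4 (Takai–Lombardo reagent), THF/CH2Cl2, 0 °C → rt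
Reagents that add atoms: dibromomethane, BrCBr
Why: Takai–Lombardo methylenation is non-basic, so the enolisable ketone should be methylenated without epimerising C9 or eliminating the β-silyloxy group.

Step 12
Reactants: 20 the tris-silyl ether
Product: 21 (2E,6S,7S)-6-[(tert-butyldimethylsilyl)oxy]-2-methyl-8-methylidene-7-[4-(trimethylsilyl)but-3-yn-1-yl]undec-2-ene-1,11-diol
Conditions: CSA (cat.), MeOH/CH2Cl2, 0 °C
Reagents that add atoms: none
Why: Acid-catalysed methanolysis should remove the two primary TBS ethers much faster than the hindered secondary one, and the alkynyl C–Si bond is stable to acid.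

Step 13
Reactants: 21 the 1,11-diol
Product: 22 (2E,6S,7S)-6-[(tert-butyldimethylsilyl)oxy]-2-methyl-8-methylidene-7-[4-(trimethylsilyl)but-3-yn-1-yl]undec-2-enedial
Conditions: Dess–Martin periodinane, CH2Cl2, 0 °C → rt
Reagents that add atoms: none
Why: Dess–Martin oxidation converts the allylic alcohol to the E-enal and the saturated alcohol to the aldehyde under near-neutral conditions.

Step 14
Reactants: 22 the acyclic ene–enal–aldehyde
Product: 25 (1R,2R,4aR,5S,6S,8aS)-6-[(tert-butyldimethylsilyl)oxy]-2-hydroxy-1,4a-dimethyl-5-[4-(trimethylsilyl)but-3-yn-1-yl]decahydronaphthalene-1-carbaldehyde, via tertiary C10 radical 23 (not isolated), via ring-B iron enolate 24 (not isolated)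
Conditions: Fe(acac)3 (30 mol%), PhSiH2(Oi-Pr), (CH2OH)2, ClCH2CH2Cl, degassed, 0 °C → rt
Reagents that add atoms: none
Why: Iron-hydride hydrogen-atom transfer to the electron-rich 1,1-disubstituted alkene (H to C20) gives the tertiary C10 radical 23, which adds 6-exo-trig to C5, the β-carbon of the E-enal, closing ring B; the α-formyl radical is reduced by Fe(II) to the iron enolate 24 (radical–polar crossover), which closes ring A last by a 6-(enolexo)-exo-trig aldol addition of C4 to the C3 aldehyde. The closest known reaction type is the MHAT-initiated (Mukaiyama-type) radical conjugate addition–aldol polycyclization of alkene/enal/carbonyl substrates, which gives trans-decalins with a hydroxyl next to a formyl-bearing quaternary carbon. C5 and C10 are controlled by C9 (reinforced by C8): ring B forms through a chair in which the C9 side chain, the C8 silyloxy group and the enal arm on C5 are equatorial, and 1,2-strain at the planar radical puts the small methyl next to C8 (axial) and the C1–C3 chain equatorial, i.e. trans ring fusion. C4 and C3 are set in a chelated Zimmerman–Traxler chair on this template, with the aldehyde oxygen and the enolate carbon C19 equatorial and the C4 methyl axial, giving the equatorial 3-OH cis to both axial methyl groups. Chemoselectivity is needed at three points and is secured by the substrate: only C10=C20 is an electron-rich alkene for hydrogen-atom transfer (the enal is electron-poor, the alkyne is silylated), the nucleophilic tertiary radical is polarity-matched to the enal and not to the alkyne (5-exo-dig), and the C8 oxygen carries a silyl group so that no weak C–H lies 1,5 to the radical. The enolate is generated only at C4, so the regiochemistry of the aldol is fixed by the radical step.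

Step 15
Reactants: 25 the bicyclic β-hydroxy aldehyde
Product: 27 (1S,2R,4aR,5S,6S,8aS)-5-(but-3-yn-1-yl)-6-[(tert-butyldimethylsilyl)oxy]-1-(hydroxymethyl)-1,4a-dimethyldecahydronaphthalen-2-ol, via C-silylated 1,3-diol 26 (not isolated)
Conditions: NaBH4, MeOH, 0 °C; then K2CO3, rt
Reagents that add atoms: none
Why: Borohydride reduction of the aldehyde should outrun retro-aldol, and K2CO3/MeOH protodesilylates the alkyne while the secondary TBS ether survives.

Step 16
Reactants: 27 the alkynyl diol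
Product: 29 (1S,2R,4aR,5S,6S,8aS)-6-[(tert-butyldimethylsilyl)oxy]-1-(hydroxymethyl)-5-[(3E)-5-hydroxy-3-methylpent-3-en-1-yl]-1,4a-dimethyldecahydronaphthalen-2-ol, via E-alkenyldimethylalane 28 (not isolated)
Conditions: AlMe3 (excess), Cp2ZrCl2 (cat.), CH2Cl2, 0 °C → rt; then n-BuLi, (CH2O)n, THF, −30 °C → rt
Reagents that add atoms: trimethylaluminium, C[Al](C)C; formaldehyde (as paraformaldehyde), C=O
Why: Negishi zirconium-catalysed carboalumination adds Me and Al syn across the terminal alkyne with Al on the terminal carbon, and the alanate is hydroxymethylated with retention, which should give the 13E allylic alcohol; the free hydroxyls are only converted to aluminium alkoxides.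

Step 17
Reactants: 29 the triol
Product: 30 (1S,2R,4aR,5S,6S,8aS)-6-[(tert-butyldimethylsilyl)oxy]-1-{[(tert-butyldiphenylsilyl)oxy]methyl}-5-{(3E)-5-[(tert-butyldiphenylsilyl)oxy]-3-methylpent-3-en-1-yl}-1,4a-dimethyldecahydronaphthalen-2-ol
Conditions: TBDPSCl (2.2 equiv), imidazole, CH2Cl2, 0 °C → rt
Reagents that add atoms: tert-butyldiphenylsilyl chloride, CC(C)(C)[Si](Cl)(c1ccccc1)c1ccccc1
Why: The bulky silyl chloride should silylate the two primary hydroxyls and leave the 3-OH, a secondary alcohol next to quaternary C4, free.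

Step 18
Reactants: 30 the bis-TBDPS ether with free 3-OH; 31 angelic acid
Product: 33 the 3-O-[(2Z)-2-methylbut-2-enoyl] ester of 30, via angelic 2,4,6-trichlorobenzoic anhydride 32 (not isolated)
Conditions: 31, 2,4,6-trichlorobenzoyl chloride, Et3N, toluene, rt; then 30, 75 °C
Reagents that add atoms: none
Why: Yamaguchi-type mixed-anhydride esterification without a nucleophilic catalyst should acylate the hindered alcohol while avoiding Z→E isomerisation of the angelate to the tiglate.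

Step 19
Reactants: 33 the angelate
Product: 34 (1S,2R,4aR,5S,6S,8aS)-1-{[(tert-butyldiphenylsilyl)oxy]methyl}-5-{(3E)-5-[(tert-butyldiphenylsilyl)oxy]-3-methylpent-3-en-1-yl}-6-hydroxy-1,4a-dimethyldecahydronaphthalen-2-yl (2Z)-2-methylbut-2-enoate
Conditions: HF·pyridine, pyridine, THF, 0 °C → rt
Reagents that add atoms: none
Why: Under acidic fluoride the TBS ether should be cleaved while the TBDPS ethers, which are far more stable to these conditions, and the ester remain.

Step 20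
Reactants: 34 the C8 alcohol
Product: 35 (1S,2R,4aR,5S,8aS)-1-{[(tert-butyldiphenylsilyl)oxy]methyl}-5-{(3E)-5-[(tert-butyldiphenylsilyl)oxy]-3-methylpent-3-en-1-yl}-1,4a-dimethyl-6-oxodecahydronaphthalen-2-yl (2Z)-2-methylbut-2-enoate
Conditions: Dess–Martin periodinane, CH2Cl2, rt
Reagents that add atoms: none
Why: Neutral oxidation of the secondary alcohol gives the C8 ketone; the equatorial C9 side chain is the thermodynamic epimer.

Step 21
Reactants: 35 the C8 ketone
Product: 36 (1S,2R,4aS,5R,8aS)-1-{[(tert-butyldiphenylsilyl)oxy]methyl}-5-{(3E)-5-[(tert-butyldiphenylsilyl)oxy]-3-methylpent-3-en-1-yl}-1,4a-dimethyl-6-methylidenedecahydronaphthalen-2-yl (2Z)-2-methylbut-2-enoate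
Conditions: Zn, CH2Br2, TiCl4 (Takai–Lombardo reagent), THF/CH2Cl2, 0 °C → rt
Reagents that add atoms: dibromomethane, BrCBr
Why: Takai–Lombardo methylenation is selective for ketones over esters and non-basic, so the angelate and C9 should be left untouched.

Step 22
Reactants: 36 the bis-TBDPS ether of the target
Product: 37 (1S,2R,4aS,5R,8aS)-1-(hydroxymethyl)-5-[(3E)-5-hydroxy-3-methylpent-3-en-1-yl]-1,4a-dimethyl-6-methylidenedecahydronaphthalen-2-yl (2Z)-2-methylbut-2-enoate (CNP0118197.1)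
Conditions: TBAF, AcOH, THF, rt
Reagents that add atoms: none
Why: Buffered fluoride removes both TBDPS groups, and the acetic acid buffer should suppress 3→19 acyl migration and ester cleavage.

**Compound list**

1 | ethyl pent-4-enoate | C=CCCC(=O)OCC | starting material
2 | methacrolein | C=C(C)C=O | starting material
3 | ethyl (4E)-5-methyl-6-oxohex-4-enoate | CCOC(=O)CC/C=C(\C)C=O | intermediate
4 | ethyl (4E)-6-hydroxy-5-methylhex-4-enoate | CCOC(=O)CC/C=C(\C)CO | intermediate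
5 | ethyl (4E)-6-[(tert-butyldimethylsilyl)oxy]-5-methylhex-4-enoate | CCOC(=O)CC/C=C(\C)CO[Si](C)(C)C(C)(C)C | intermediate
6 | (4E)-6-[(tert-butyldimethylsilyl)oxy]-5-methylhex-4-enal | O=CCC/C=C(\C)CO[Si](C)(C)C(C)(C)C | intermediate
7 | hex-5-ynoic acid | C#CCCCC(=O)O | starting material
8 | trimethylsilyl 6-(trimethylsilyl)hex-5-ynoate (not isolated) | C[Si](C)(C)C#CCCCC(=O)O[Si](C)(C)C | intermediate
9 | 6-(trimethylsilyl)hex-5-ynoic acid | C[Si](C)(C)C#CCCCC(=O)O | intermediate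
10 | (4R)-4-benzyl-1,3-oxazolidin-2-one | O=C1OC[C@@H](Cc2ccccc2)N1 | starting material
11 | 6-(trimethylsilyl)hex-5-ynoic pivalic anhydride (not isolated) | C[Si](C)(C)C#CCCCC(=O)OC(=O)C(C)(C)C | intermediate
12 | (4R)-4-benzyl-3-[6-(trimethylsilyl)hex-5-ynoyl]-1,3-oxazolidin-2-one | C[Si](C)(C)C#CCCCC(=O)N1[C@H](Cc2ccccc2)COC1=O | intermediate
13 | dibutylboron Z-enolate of 12 (not isolated) | CCCCB(CCCC)O/C(=C\CCC#C[Si](C)(C)C)N1[C@H](Cc2ccccc2)COC1=O | intermediate
14 | (4R)-4-benzyl-3-[(2R,3S,6E)-8-[(tert-butyldimethylsilyl)oxy]-3-hydroxy-7-methyl-2-[4-(trimethylsilyl)but-3-yn-1-yl]oct-6-enoyl]-1,3-oxazolidin-2-one | O[C@@H](CC/C=C(\C)CO[Si](C)(C)C(C)(C)C)[C@@H](CCC#C[Si](C)(C)C)C(=O)N1[C@H](Cc2ccccc2)COC1=O | intermediate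
15 | (2R,3S,6E)-8-[(tert-butyldimethylsilyl)oxy]-3-hydroxy-N-methoxy-N,7-dimethyl-2-[4-(trimethylsilyl)but-3-yn-1-yl]oct-6-enamide | O[C@@H](CC/C=C(\C)CO[Si](C)(C)C(C)(C)C)[C@@H](CCC#C[Si](C)(C)C)C(=O)N(C)OC | intermediate
16 | (2R,3S,6E)-3,8-bis[(tert-butyldimethylsilyl)oxy]-N-methoxy-N,7-dimethyl-2-[4-(trimethylsilyl)but-3-yn-1-yl]oct-6-enamide | CC(C)(C)[Si](C)(C)O[C@@H](CC/C=C(\C)CO[Si](C)(C)C(C)(C)C)[C@@H](CCC#C[Si](C)(C)C)C(=O)N(C)OC | intermediate
17 | (3-bromopropoxy)(tert-butyl)dimethylsilane | BrCCCO[Si](C)(C)C(C)(C)C | starting material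
18 | {3-[(tert-butyldimethylsilyl)oxy]propyl}magnesium bromide (not isolated) | Br[Mg]CCCO[Si](C)(C)C(C)(C)C | intermediate
19 | (5R,6S,9E)-1,6,11-tris[(tert-butyldimethylsilyl)oxy]-10-methyl-5-[4-(trimethylsilyl)but-3-yn-1-yl]undec-9-en-4-one | CC(C)(C)[Si](C)(C)O[C@@H](CC/C=C(\C)CO[Si](C)(C)C(C)(C)C)[C@@H](CCC#C[Si](C)(C)C)C(=O)CCCO[Si](C)(C)C(C)(C)C | intermediate
20 | (2E,6S,7S)-1,6,11-tris[(tert-butyldimethylsilyl)oxy]-2-methyl-8-methylidene-7-[4-(trimethylsilyl)but-3-yn-1-yl]undec-2-ene | CC(C)(C)[Si](C)(C)O[C@@H](CC/C=C(\C)CO[Si](C)(C)C(C)(C)C)[C@@H](CCC#C[Si](C)(C)C)C(=C)CCCO[Si](C)(C)C(C)(C)C | intermediate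
21 | (2E,6S,7S)-6-[(tert-butyldimethylsilyl)oxy]-2-methyl-8-methylidene-7-[4-(trimethylsilyl)but-3-yn-1-yl]undec-2-ene-1,11-diol | CC(C)(C)[Si](C)(C)O[C@@H](CC/C=C(\C)CO)[C@@H](CCC#C[Si](C)(C)C)C(=C)CCCO | intermediate
22 | (2E,6S,7S)-6-[(tert-butyldimethylsilyl)oxy]-2-methyl-8-methylidene-7-[4-(trimethylsilyl)but-3-yn-1-yl]undec-2-enedial | CC(C)(C)[Si](C)(C)O[C@@H](CC/C=C(\C)C=O)[C@@H](CCC#C[Si](C)(C)C)C(=C)CCC=O | intermediate
23 | tertiary C10 radical formed from 22 by H-atom transfer to the methylidene carbon (not isolated) | CC(C)(C)[Si](C)(C)O[C@@H](CC/C=C(\C)C=O)[C@@H](CCC#C[Si](C)(C)C)[C](C)CCC=O | intermediate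
24 | ring-B iron enolate, monocyclic, drawn as the free enolate anion with the iron(III) counter-ion omitted (not isolated) | CC(C)(C)[Si](C)(C)O[C@H]1CC[C@H](/C(C)=C/[O-])[C@@](C)(CCC=O)[C@@H]1CCC#C[Si](C)(C)C | intermediate
25 | (1R,2R,4aR,5S,6S,8aS)-6-[(tert-butyldimethylsilyl)oxy]-2-hydroxy-1,4a-dimethyl-5-[4-(trimethylsilyl)but-3-yn-1-yl]decahydronaphthalene-1-carbaldehyde | CC(C)(C)[Si](C)(C)O[C@H]1CC[C@H]2[C@@](C)(CC[C@@H](O)[C@]2(C)C=O)[C@@H]1CCC#C[Si](C)(C)C | intermediate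
26 | (1S,2R,4aR,5S,6S,8aS)-6-[(tert-butyldimethylsilyl)oxy]-1-(hydroxymethyl)-1,4a-dimethyl-5-[4-(trimethylsilyl)but-3-yn-1-yl]decahydronaphthalen-2-ol (not isolated) | CC(C)(C)[Si](C)(C)O[C@H]1CC[C@H]2[C@@](C)(CC[C@@H](O)[C@]2(C)CO)[C@@H]1CCC#C[Si](C)(C)C | intermediate
27 | (1S,2R,4aR,5S,6S,8aS)-5-(but-3-yn-1-yl)-6-[(tert-butyldimethylsilyl)oxy]-1-(hydroxymethyl)-1,4a-dimethyldecahydronaphthalen-2-ol | CC(C)(C)[Si](C)(C)O[C@H]1CC[C@H]2[C@@](C)(CC[C@@H](O)[C@]2(C)CO)[C@@H]1CCC#C | intermediate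
28 | E-alkenyldimethylalane from 27, hydroxyls drawn free (not isolated) | CC(C)(C)[Si](C)(C)O[C@H]1CC[C@H]2[C@@](C)(CC[C@@H](O)[C@]2(C)CO)[C@@H]1CC/C(C)=C/[Al](C)C | intermediate
29 | (1S,2R,4aR,5S,6S,8aS)-6-[(tert-butyldimethylsilyl)oxy]-1-(hydroxymethyl)-5-[(3E)-5-hydroxy-3-methylpent-3-en-1-yl]-1,4a-dimethyldecahydronaphthalen-2-ol | CC(C)(C)[Si](C)(C)O[C@H]1CC[C@H]2[C@@](C)(CC[C@@H](O)[C@]2(C)CO)[C@@H]1CC/C(C)=C/CO | intermediate
30 | (1S,2R,4aR,5S,6S,8aS)-6-[(tert-butyldimethylsilyl)oxy]-1-{[(tert-butyldiphenylsilyl)oxy]methyl}-5-{(3E)-5-[(tert-butyldiphenylsilyl)oxy]-3-methylpent-3-en-1-yl}-1,4a-dimethyldecahydronaphthalen-2-ol | CC(C)(C)[Si](C)(C)O[C@H]1CC[C@H]2[C@@](C)(CC[C@@H](O)[C@]2(C)CO[Si](c3ccccc3)(c4ccccc4)C(C)(C)C)[C@@H]1CC/C(C)=C/CO[Si](c5ccccc5)(c6ccccc6)C(C)(C)C | intermediate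
31 | angelic acid, (2Z)-2-methylbut-2-enoic acid | C/C=C(/C)C(=O)O | starting material
32 | angelic 2,4,6-trichlorobenzoic anhydride (not isolated) | C/C=C(/C)C(=O)OC(=O)c1c(Cl)cc(Cl)cc1Cl | intermediate
33 | (1S,2R,4aR,5S,6S,8aS)-6-[(tert-butyldimethylsilyl)oxy]-1-{[(tert-butyldiphenylsilyl)oxy]methyl}-5-{(3E)-5-[(tert-butyldiphenylsilyl)oxy]-3-methylpent-3-en-1-yl}-1,4a-dimethyldecahydronaphthalen-2-yl (2Z)-2-methylbut-2-enoate | CC(C)(C)[Si](C)(C)O[C@H]1CC[C@H]2[C@@](C)(CC[C@@H](OC(=O)/C(C)=C\C)[C@]2(C)CO[Si](c3ccccc3)(c4ccccc4)C(C)(C)C)[C@@H]1CC/C(C)=C/CO[Si](c5ccccc5)(c6ccccc6)C(C)(C)C | intermediate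
34 | (1S,2R,4aR,5S,6S,8aS)-1-{[(tert-butyldiphenylsilyl)oxy]methyl}-5-{(3E)-5-[(tert-butyldiphenylsilyl)oxy]-3-methylpent-3-en-1-yl}-6-hydroxy-1,4a-dimethyldecahydronaphthalen-2-yl (2Z)-2-methylbut-2-enoate | O[C@H]1CC[C@H]2[C@@](C)(CC[C@@H](OC(=O)/C(C)=C\C)[C@]2(C)CO[Si](c3ccccc3)(c4ccccc4)C(C)(C)C)[C@@H]1CC/C(C)=C/CO[Si](c5ccccc5)(c6ccccc6)C(C)(C)C | intermediate
35 | (1S,2R,4aR,5S,8aS)-1-{[(tert-butyldiphenylsilyl)oxy]methyl}-5-{(3E)-5-[(tert-butyldiphenylsilyl)oxy]-3-methylpent-3-en-1-yl}-1,4a-dimethyl-6-oxodecahydronaphthalen-2-yl (2Z)-2-methylbut-2-enoate | O=C1CC[C@H]2[C@@](C)(CC[C@@H](OC(=O)/C(C)=C\C)[C@]2(C)CO[Si](c3ccccc3)(c4ccccc4)C(C)(C)C)[C@@H]1CC/C(C)=C/CO[Si](c5ccccc5)(c6ccccc6)C(C)(C)C | intermediate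
36 | (1S,2R,4aS,5R,8aS)-1-{[(tert-butyldiphenylsilyl)oxy]methyl}-5-{(3E)-5-[(tert-butyldiphenylsilyl)oxy]-3-methylpent-3-en-1-yl}-1,4a-dimethyl-6-methylidenedecahydronaphthalen-2-yl (2Z)-2-methylbut-2-enoate | C=C1CC[C@H]2[C@@](C)(CC[C@@H](OC(=O)/C(C)=C\C)[C@]2(C)CO[Si](c3ccccc3)(c4ccccc4)C(C)(C)C)[C@@H]1CC/C(C)=C/CO[Si](c5ccccc5)(c6ccccc6)C(C)(C)C | intermediate
37 | (1S,2R,4aS,5R,8aS)-1-(hydroxymethyl)-5-[(3E)-5-hydroxy-3-methylpent-3-en-1-yl]-1,4a-dimethyl-6-methylidenedecahydronaphthalen-2-yl (2Z)-2-methylbut-2-enoate | C=C1CC[C@H]2[C@@](C)(CC[C@@H](OC(=O)/C(C)=C\C)[C@]2(C)CO)[C@@H]1CC/C(C)=C/CO | target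

**Totals and risks**

Total step count: 22. Longest linear sequence: 20 steps (steps 1–4, then 7–22).

The three steps most likely to fail:

Step 14. The process at risk is the relay of stereochemistry and the timing of the two ring closures: facial control at the planar C10 radical may be weak (cis ring fusion), the enolate may be protonated before the aldol, or the radical may be captured 5-exo-dig by the silylalkyne. The fallback separates the radical and the polar stage and sets out from diol 21. Only the allylic alcohol is oxidised with MnO2 to (2E,6S,7S)-6-[(tert-butyldimethylsilyl)oxy]-11-hydroxy-2-methyl-8-methylidene-7-[4-(trimethylsilyl)but-3-yn-1-yl]undec-2-enal F1, and the remaining primary alcohol is capped with TESCl/imidazole to give its 11-O-triethylsilyl ether F2. The same iron-hydride initiation is then run in ethanol (Fe(acac)3, PhSiH3, EtOH/(CH2OH)2), so that ring B closes by radical conjugate addition and the enolate is simply protonated, giving 2-{(1R,2R,3S,4S)-4-[(tert-butyldimethylsilyl)oxy]-2-methyl-2-[3-(triethylsilyloxy)propyl]-3-[4-(trimethylsilyl)but-3-yn-1-yl]cyclohexyl}propanal F3 as a mixture at the aldehyde α-carbon. Because only one position is enolisable, TBSOTf/Et3N converts F3 regiospecifically into the tert-butyldimethylsilyl enol ether F4, in which the two epimers converge. Swern oxidation of the primary triethylsilyl ether gives the enol ether aldehyde F5, and BF3·OEt2 at −78 °C closes ring A by an intramolecular Mukaiyama aldol addition, coming back to the route at 25.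

Step 18. The process at risk is slow acylation of the hindered 3-hydroxyl, which gives the activated angelate time to isomerise to the tiglate. The fallback builds the Z-enoate on the molecule and sets out from 30: DCC/DMAP esterification with 2-[bis(2,2,2-trifluoroethoxy)phosphoryl]propanoic acid gives the 3-O-{2-[bis(2,2,2-trifluoroethoxy)phosphoryl]propanoyl} ester of 30 F6, and Still–Gennari olefination with acetaldehyde (KHMDS, 18-crown-6, THF, −78 °C) gives the (2Z)-2-methylbut-2-enoate, coming back at 33.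

Step 21. The process at risk is sluggish methylenation of the hindered C8 ketone, during which the reagent may attack or isomerise the conjugated ester. The fallback moves the methylenation in front of the esterification and sets out from 30. HF·pyridine frees the C8 alcohol to give (1S,2R,4aR,5S,6S,8aS)-1-{[(tert-butyldiphenylsilyl)oxy]methyl}-5-{(3E)-5-[(tert-butyldiphenylsilyl)oxy]-3-methylpent-3-en-1-yl}-1,4a-dimethyldecahydronaphthalene-2,6-diol F7, and Dess–Martin oxidation gives the corresponding (1S,4aR,5S,8aS)-2,6-dione F8. Ph3P=CH2 should methylenate only the C8 ketone, since the C3 ketone is flanked by quaternary C4, giving the (1S,4aS,5R,8aS)-6-methylidene-2-one F9. NaBH4 then returns the equatorial 3-alcohol by hydride delivery anti to the two axial methyl groups, giving the (1S,2R,4aS,5R,8aS)-6-methylidene-2-ol F10, and the esterification of step 18 leads back to the route at 36.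

Further compounds

F1 | step 14 | (2E,6S,7S)-6-[(tert-butyldimethylsilyl)oxy]-11-hydroxy-2-methyl-8-methylidene-7-[4-(trimethylsilyl)but-3-yn-1-yl]undec-2-enal | CC(C)(C)[Si](C)(C)O[C@@H](CC/C=C(\C)C=O)[C@@H](CCC#C[Si](C)(C)C)C(=C)CCCO
F2 | step 14 | (2E,6S,7S)-6-[(tert-butyldimethylsilyl)oxy]-2-methyl-8-methylidene-11-[(triethylsilyl)oxy]-7-[4-(trimethylsilyl)but-3-yn-1-yl]undec-2-enal | CC(C)(C)[Si](C)(C)O[C@@H](CC/C=C(\C)C=O)[C@@H](CCC#C[Si](C)(C)C)C(=C)CCCO[Si](CC)(CC)CC
F3 | step 14 | 2-{(1R,2R,3S,4S)-4-[(tert-butyldimethylsilyl)oxy]-2-methyl-2-[3-(triethylsilyloxy)propyl]-3-[4-(trimethylsilyl)but-3-yn-1-yl]cyclohexyl}propanal (both α-epimers) | CC(C)(C)[Si](C)(C)O[C@H]1CC[C@H](C(C)C=O)[C@@](C)(CCCO[Si](CC)(CC)CC)[C@@H]1CCC#C[Si](C)(C)C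
F4 | step 14 | tert-butyldimethylsilyl enol ether of F3 (E/Z mixture) | CC(C)(C)[Si](C)(C)O[C@H]1CC[C@H](C(C)=CO[Si](C)(C)C(C)(C)C)[C@@](C)(CCCO[Si](CC)(CC)CC)[C@@H]1CCC#C[Si](C)(C)C
F5 | step 14 | 3-{(1R,2S,3S,6S)-3-[(tert-butyldimethylsilyl)oxy]-6-{1-[(tert-butyldimethylsilyl)oxy]prop-1-en-2-yl}-1-methyl-2-[4-(trimethylsilyl)but-3-yn-1-yl]cyclohexyl}propanal | CC(C)(C)[Si](C)(C)O[C@H]1CC[C@H](C(C)=CO[Si](C)(C)C(C)(C)C)[C@@](C)(CCC=O)[C@@H]1CCC#C[Si](C)(C)C
F6 | step 18 | 3-O-{2-[bis(2,2,2-trifluoroethoxy)phosphoryl]propanoyl} ester of 30 | CC(C)(C)[Si](C)(C)O[C@H]1CC[C@H]2[C@@](C)(CC[C@@H](OC(=O)C(C)P(=O)(OCC(F)(F)F)OCC(F)(F)F)[C@]2(C)CO[Si](c3ccccc3)(c4ccccc4)C(C)(C)C)[C@@H]1CC/C(C)=C/CO[Si](c5ccccc5)(c6ccccc6)C(C)(C)C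
F7 | step 21 | (1S,2R,4aR,5S,6S,8aS)-1-{[(tert-butyldiphenylsilyl)oxy]methyl}-5-{(3E)-5-[(tert-butyldiphenylsilyl)oxy]-3-methylpent-3-en-1-yl}-1,4a-dimethyldecahydronaphthalene-2,6-diol | O[C@H]1CC[C@H]2[C@@](C)(CC[C@@H](O)[C@]2(C)CO[Si](c3ccccc3)(c4ccccc4)C(C)(C)C)[C@@H]1CC/C(C)=C/CO[Si](c5ccccc5)(c6ccccc6)C(C)(C)C
F8 | step 21 | (1S,4aR,5S,8aS)-1-{[(tert-butyldiphenylsilyl)oxy]methyl}-5-{(3E)-5-[(tert-butyldiphenylsilyl)oxy]-3-methylpent-3-en-1-yl}-1,4a-dimethyloctahydronaphthalene-2,6-dione | O=C1CC[C@H]2[C@@](C)(CCC(=O)[C@]2(C)CO[Si](c3ccccc3)(c4ccccc4)C(C)(C)C)[C@@H]1CC/C(C)=C/CO[Si](c5ccccc5)(c6ccccc6)C(C)(C)C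
F9 | step 21 | (1S,4aS,5R,8aS)-1-{[(tert-butyldiphenylsilyl)oxy]methyl}-5-{(3E)-5-[(tert-butyldiphenylsilyl)oxy]-3-methylpent-3-en-1-yl}-1,4a-dimethyl-6-methylideneoctahydronaphthalen-2(1H)-one | C=C1CC[C@H]2[C@@](C)(CCC(=O)[C@]2(C)CO[Si](c3ccccc3)(c4ccccc4)C(C)(C)C)[C@@H]1CC/C(C)=C/CO[Si](c5ccccc5)(c6ccccc6)C(C)(C)C
F10 | step 21 | (1S,2R,4aS,5R,8aS)-1-{[(tert-butyldiphenylsilyl)oxy]methyl}-5-{(3E)-5-[(tert-butyldiphenylsilyl)oxy]-3-methylpent-3-en-1-yl}-1,4a-dimethyl-6-methylidenedecahydronaphthalen-2-ol | C=C1CC[C@H]2[C@@](C)(CC[C@@H](O)[C@]2(C)CO[Si](c3ccccc3)(c4ccccc4)C(C)(C)C)[C@@H]1CC/C(C)=C/CO[Si](c5ccccc5)(c6ccccc6)C(C)(C)C
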